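The runs come from a simulation with made-up constants.

**Late slowness.** Ask first how slow the late flask is: these readings stop moving within hours.

| setting | grey | amber | Wednesday's | Tuesday's | Thursday's |
|---|---|---|---|---|---|
| starting material | 0.050 M | 0.050 M | 0.050 M | 0.050 M | 0.050 M |
| partner | 2.5 equiv | 2.5 equiv | 2.50 equiv | 2.50 equiv | 2.50 equiv |
| scavenger | 0.58 equiv | 2.1 equiv | 0.800 equiv | 1.60 equiv | 3.20 equiv |
| initiator | 1.9 mol% | 1.9 mol% | 1.9 mol% | 1.9 mol% | 1.9 mol% |
| remark | run made earlier | run made earlier |  |  |  |
| time |  |  | 2.5 d | 2.5 d | 2.5 d |

| run | time / h | starting material / % | target / % |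
|---|---|---|---|
| grey | 3.00 | 84.7 | 12.6 |
| grey | 8.00 | 78.5 | 16.5 |
| grey | 20.0 | 77.4 | 17.9 |
| grey | 40.0 | 79.0 | 18.6 |
| amber | 10.0 | 77.8 | 17.8 |
| amber | 20.0 | 77.7 | 19.1 |
| amber | 30.0 | 78.0 | 17.9 |
| amber | 40.0 | 77.8 | 18.5 |

(readings scatter by 0.5 percentage points)



- part of the starting material that has reacted at the end, Wednesday's
- part of the starting material that has reacted at the end, Tuesday's
- part of the starting material that has reacted at the end, Thursday's
- what raising the equivalents of scavenger from its lowest to its highest value here does to the part of the starting material that has reacted (changes below 5 percentage points count as none) (it falls / it rises / no change)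

**Fade time.** Take the amber mean: 22.2% of the charge has reacted at the stop. At 3.00 h the grey run still lacked 6.88% of the charge, which reads as a half-life near 1.78 h for the activity. The last amber reading lies 22.5 half-lives out, so treat the flask as stopped.

**My bracket.** Below, assume reacted material stays reacted and take the lowest late value, 21.0%. Above, take the highest late value, 22.6%. The late grey and amber means differ by 0.38 percentage points, against a margin of 5 points, although amber holds 3.62 times grey's scavenger. Put Wednesday's, Tuesday's and Thursday's inside this bracket at 2.5 d, and expect no change. Thursday's is the least secure, as its scavenger lies beyond amber's.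

**Chain length.** Follow one chain, assuming each initiator starts two. The charge then starts 3.80% chains, giving 5.84 molecules reacted per chain started: the kinetic chain length. With the same chance of ending at each fork, a chain's mean length is the reciprocal of that chance, so it goes on with chance 0.829. Check this: amber's readings leave 3.85% of the charge as neither starting material nor target, beside those 3.80% chains.

**The forecast.** It gives 22%, 22% and 22%, with no change. Its ground: "Time is therefore not limiting". That stands above my lower bound and below my upper one.

**The result.** The flasks give 22.3%, 22.3% and 22.3%: no change, a shift of 0.037 points. Tuesday's ends with less initiator, 0% of its charge, than starting material, 78%.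

    initiator → 2 initiating radical (k = 1.10 × 10⁻⁴ s⁻¹)
    starting material + initiating radical → capped initiator + first chain carrier (k = 3.48 × 10⁵ M⁻¹ s⁻¹)
    partner + first chain carrier → target + second chain carrier (k = 1070 M⁻¹ s⁻¹)
    starting material + second chain carrier → released group + first chain carrier (k = 7980 M⁻¹ s⁻¹)
    first chain carrier → ended carrier (k = 25.8 s⁻¹)
    2 first chain carrier → ended chains (k = 7.30 × 10⁷ M⁻¹ s⁻¹)
    partner + released group ⇌ idle adduct, settled at all times (K = 14.3 M⁻¹)
    scavenger + released group → scavenged by-product (k = 0.0629 M⁻¹ s⁻¹)

Tuesday's chain length comes to 5.87. At the fork, partner meets first chain carrier against its ending, so scale the read odds, 4.84 to one, with partner. A neighbour of Thursday's with 6.20 equiv then has length 13.0, hence 49.4% reacted; that neighbour gives 49.7%.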